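## The problem

The target is a pentacycle on a pyrrolo[1,2-a]azepine core (N4, C5 to C9, C9a, C1 to C3). A 3-methylbutenolide is fused across C5–C6 so that C5 is an N,O-acetal carbon; C9 is a quaternary spiro carbon carrying the ring oxygen of an α-methyl-γ-lactone; C3 carries a second α-methyl-γ-lactone through its carbinol carbon. Seven stereocentres have to be set: C3 and C9a (trans on the pyrrolidine), C9, the side-lactone carbinol carbon, the two methyl-bearing lactone carbons and C5. C9a can steer the addition that creates C9, and C3 the one that creates the side-lactone carbinol carbon, because each new centre is formed next to the ring nitrogen, where a metal chelate can fix the conformation. The two methyl-bearing carbons lie 1,3 to their neighbours and need opposite relative senses (methyl trans to the pyrrolidinyl group on the spiro lactone, cis to it on the side lactone), so they are better imported than induced; C5 equilibrates through ring opening and can only be set last. The aminal butenolide does not tolerate organometallic reagents, hydride or strong base, α-amino aldehydes and ketones epimerise at the ring carbon, and a free N–H next to either γ-lactone invites O-to-N acyl transfer to a six-membered lactam. The feature that opens the key step is that C3 and C9a each bear an oxygenated carbon: the side-lactone carbinol carbon, C3, C2, C1, C9a and C9 form a C2-symmetric 1,2,5,6-tetrafunctional hexane bridged by N at positions 2 and 5, which is the carbon chain of a 3,4-dideoxyhexitol. Both N–C bonds of the pyrrolidine can therefore come from one primary amine and two homochiral secondary sulfonates.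

## Retrosynthesis

**35 to 31 and 32.** The N4–C5 bond, the lactone O–C5 bond and the C6–C(α) bond of the butenolide are cut, so the three butenolide carbons that are not part of the azepine come from pyruvic acid 32. The precursor is the secondary amine 31, whose C5 is a dioxolane-masked aldehyde. Acid unmasks it to amino aldehyde 33, which closes the azepine as enamine 34 and is annulated. This cut is preferred to carrying a preformed butenolide arm because no butenolide would survive the organometallic steps, and it leaves the most fragile ring and the labile C5 centre for the last step. The forward reaction must form the C–C bond at the enamine carbon and must keep the amine protonated until it has condensed.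

**31 to 29 via 30.** The N-benzyl group is restored, and both lactone carbonyls are traced back to primary alcohols, giving the amino tetraol 29. Cutting both lactones at the oxidation level of 1,4-diols lets one desilylation and one oxidation serve both arms, and keeps lactones out of every Grignard step. The forward oxidation must take primary hydroxyl in preference to the secondary carbinol and to the tertiary amine.

**29 to 24 and 26 via 28.** The bond between the side-lactone carbinol carbon and its CH2 is cut. Aldehyde 24 takes the Grignard reagent 27, made from the (R)-bromide 26, which brings the methyl stereocentre from the chiral pool (25). The alternative of a 2-(alkoxycarbonyl)allyl reagent followed by hydrogenation was set aside because the same trick gives the wrong methyl configuration on the spiro lactone, and one method for both arms is wanted. The forward step needs Cram-chelate control by the N-benzyl nitrogen to give the (S) carbinol of 28.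

**24 to 18 and 20 via 23 and 22.** The C9–CH2 bond of the spiro lactone is cut. Of the two C–C bonds at C9 this is the one to form last, because chelate-controlled attack of the lactone carbon (Grignard 21 from the (S)-bromide 20, from 19) on ketone 18 gives 9S; the reverse order would need Felkin control. Ketone 18 already holds C8, C7, C6 and the masked C5. Removal of one silyl group (23) and oxidation then expose the second arm.

**18 to 13 and 14 via 17.** The ketone C–C bond is cut to aldehyde 15 and Grignard reagent 16 from the commercial bromo acetal 14. The carbinol configuration of 17 is irrelevant because it is oxidised. A dioxolane is chosen for C5 because it survives Grignard reagents, fluoride, oxidation and hydrogenolysis.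

**13 to 11 via 12.** The two hydroxymethyl arms of diol 12 are homotopic, so monosilylation differentiates them without any regiochemical question. Diol 12 comes from the bis-silyl ether 11 by fluoride, which leaves the N-benzyl group in place as the chelating group for both later additions. This is the reason for silyl rather than benzyl ethers on the arms.

**11 to 9 and 10.** Both N–C bonds are cut. Dimesylate 9 and benzylamine 10 give the trans-pyrrolidine by two SN2 displacements with inversion. The precursor is an open, C2-symmetric chain with only two stereocentres.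

**9 to 1 via 8, 6, 5, 4 and 2.** D-Mannitol supplies the chain, but its C2 and C5 have the configuration that would give the enantiomeric pyrrolidine, so one inversion at each carbon is needed before the key step. It is done on dimesylate 6 with cesium acetate (to 8 via 7) rather than by a Mitsunobu reaction, because a 1,4-diol under Mitsunobu conditions can cyclise to a tetrahydrofuran, whereas 6 has no free hydroxyl. Diol 5 comes from tetraol 4 by primary-selective silylation, and 4 from the commercial bis-acetonide 1 by deoxygenation of the 3,4-diol (2) and hydrogenation/hydrolysis.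

## Roads not taken

**Alternative 1:** Both lactone acyl carbons are removed at once. Each C(=O)–C(α) and acyl C–O bond of the saturated tetracyclic bis-lactone A1 is traced back to CO and a terminal alkene, leading to the bis(homoallylic alcohol) A2. In the forward step Pd(OAc)2 (divalent palladium) with 1,4-bis(diphenylphosphino)butane under CO/H2 would carbonylate both alkenes at the internal carbon and close both rings, creating the two methyl groups.
- Merit: four bonds, two rings and two stereocentres in one catalytic step from cheap allyl reagents. This is shorter than the chosen plan, which spends two silylations, a desilylation and an oxidation on the same atoms.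
- Weak points: each alkene can also give the linear acyl and a δ-lactone. The methyl configuration rests on 1,3-induction, and one catalyst would have to give opposite relative senses at the spiro and the side lactone. The basic amine can bind palladium. A1 also stops at the saturated azepane, so C5 and C6 would still have to be oxidised and annulated next to a tertiary amine.
- Comparison: the chosen plan gives up the shorter lactone construction for certainty of both methyl configurations (from 19 and 25) and a C5 that is already at the aldehyde oxidation level.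

**Alternative 2:** The CH2–C6 bond of the azepine is cut in the tricyclic ketone A3. Its precursor A4 carries the butenolide already bound to nitrogen as the N,O-acetal, and a cyclopropanol at the future C9. Mn(acac)3 (trivalent manganese) would open the cyclopropanol to a β-keto alkyl radical that adds to the butenolide β-carbon, and Cu(OAc)2 (divalent copper) would oxidise the adduct radical and restore the double bond.
- Merit: the aminal is made early by simple condensation and the azepine closure is convergent. It avoids the least precedented step of the chosen route (the annulation with pyruvic acid) and is the better plan in that respect.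
- Weak points: a seven-membered radical closure onto a substituted alkene carbon is slow against hydrogen abstraction. The copper-mediated elimination can give the exocyclic methylene. The aminal nitrogen is exposed to a one-electron oxidant. The C9 ketone of A3 must then take a carbon nucleophile in the presence of a butenolide, an aminal and a lactone, with face selectivity that only the tricycle decides.
- Comparison: the chosen plan keeps every organometallic step before any lactone exists and fixes C9 by a chelate next to C9a.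

**Alternative 3:** The N–C9a and O–C9 bonds are cut together. A5 comes from the open-chain amino acid A6 with a Z trisubstituted C9=C9a alkene. Iodine would trigger amination by the N-benzylamine, the β-iodoamine would close to an aziridinium ion, and the carboxylate would open it at the tertiary carbon.
- Merit: the pyrrolidine and the quaternary lactone carbon form in one stereospecific step, with the C9/C9a relationship read from alkene geometry instead of a chelate. It is shorter, and its end game (acid unmasking of A5 and aminal closure) is better precedented than step 21.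
- Weak points: the route depends on two stereodefined alkenes (the Z trisubstituted one and the tetrasubstituted enoate). The 2,5-trans selectivity rests on 1,3-induction from C3. The acetal and tert-butyl ester must survive iodine and HI. The carboxylate must outcompete iodide at the aziridinium ion.
- Comparison: the chosen plan offers a trans-pyrrolidine whose configuration is guaranteed by two SN2 inversions on chiral-pool carbons, and later centres that are set one at a time and can be corrected one at a time.

Key step: step 7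

Assumption: the N,O-acetal carbon C5 epimerises through the ring-opened iminium carboxylate, and its (S) configuration in the target is taken to be the thermodynamically preferred one.

## Route

Step 1
Reactants: 1 1,2:5,6-di-O-isopropylidene-D-mannitol (commercial bis-acetonide of D-mannitol)
Product: 2 (4S,4'S)-4,4'-[(E)-ethene-1,2-diyl]bis(2,2-dimethyl-1,3-dioxolane)
Conditions: PPh3, imidazole, I2, toluene, 110 °C
Reagents that add atoms: none
Why: Garegg–Samuelsson olefination: both hydroxyls of the vicinal diol are activated by the iodophosphonium reagent and eliminated reductively, removing the C3/C4 stereocentres while the dioxolane carbons are untouched; alkene geometry does not matter because step 2 saturates it.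

Step 2
Reactants: 2 (4S,4'S)-4,4'-[(E)-ethene-1,2-diyl]bis(2,2-dimethyl-1,3-dioxolane)
Product: 4 (2S,5S)-hexane-1,2,5,6-tetraol, via saturated bis-acetonide 3 (not isolated)
Conditions: H2 (1 atm), 10% Pd/C, MeOH, rt; filter; 1 M HCl, rt
Reagents that add atoms: none
Why: Catalytic hydrogenation of the disubstituted alkene followed by acid hydrolysis of both acetonides in the same solution; no stereocentre is touched.

Step 3
Reactants: 4 (2S,5S)-hexane-1,2,5,6-tetraol
Product: 5 (2S,5S)-1,6-bis[(tert-butyldiphenylsilyl)oxy]hexane-2,5-diol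
Conditions: TBDPSCl (2.1 equiv), imidazole, DMF, 0 °C to rt
Reagents that add atoms: tert-butyl(chloro)diphenylsilane, CC(C)(C)[Si](Cl)(c1ccccc1)c1ccccc1
Why: Regioselective silylation: the bulky silyl chloride should take the two primary hydroxyls in preference to the secondary ones.

Step 4
Reactants: 5 (2S,5S)-1,6-bis[(tert-butyldiphenylsilyl)oxy]hexane-2,5-diol
Product: 6 (2S,5S)-1,6-bis[(tert-butyldiphenylsilyl)oxy]hexane-2,5-diyl dimethanesulfonate
Conditions: MsCl, Et3N, CH2Cl2, 0 °C
Reagents that add atoms: methanesulfonyl chloride, CS(=O)(=O)Cl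
Why: Sulfonylation at oxygen, with retention at both carbinol carbons.

Step 5
Reactants: 6 (2S,5S)-1,6-bis[(tert-butyldiphenylsilyl)oxy]hexane-2,5-diyl dimethanesulfonate
Product: 8 (2R,5R)-1,6-bis[(tert-butyldiphenylsilyl)oxy]hexane-2,5-diol, via diacetate 7 (not isolated)
Conditions: CsOAc, 18-crown-6 (cat.), DMF, 70 °C; then MeOH, K2CO3 (cat.), rt
Reagents that add atoms: cesium acetate, CC(=O)[O-].[Cs+]
Why: SN2 displacement of both secondary mesylates by acetate with inversion, then methanolysis of the diacetate; with no free hydroxyl in 6, the tetrahydrofuran closure that threatens a Mitsunobu inversion of a 1,4-diol cannot occur.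

Step 6
Reactants: 8 (2R,5R)-1,6-bis[(tert-butyldiphenylsilyl)oxy]hexane-2,5-diol
Product: 9 (2R,5R)-1,6-bis[(tert-butyldiphenylsilyl)oxy]hexane-2,5-diyl dimethanesulfonate
Conditions: MsCl, Et3N, CH2Cl2, −10 °C
Reagents that add atoms: methanesulfonyl chloride, CS(=O)(=O)Cl
Why: Sulfonylation at oxygen with retention; it provides the homochiral bis-electrophile for the ring closure.

Step 7
Reactants: 9 (2R,5R)-1,6-bis[(tert-butyldiphenylsilyl)oxy]hexane-2,5-diyl dimethanesulfonate; 10 benzylamine
Product: 11 (2S,5S)-1-benzyl-2,5-bis{[(tert-butyldiphenylsilyl)oxy]methyl}pyrrolidine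
Conditions: BnNH2 (neat, 8 equiv), 75 °C
Reagents that add atoms: none
Why: Benzylamine displaces the first secondary mesylate intermolecularly by SN2 with inversion; the resulting secondary amine then displaces the second mesylate in a 5-exo-tet closure, again with inversion, forming the second N–C bond and the pyrrolidine ring. The closest known reaction type is the double displacement of homochiral hexane-2,5-diyl disulfonates by primary amines, the standard entry to trans-2,5-disubstituted pyrrolidines. Both new stereocentres (the future C3 and C9a) are set by the stereospecificity of the two SN2 events, so the (2R,5R) configuration of 9, secured from D-mannitol through the acetate inversion of step 5, becomes the (2S,5S) configuration of 11. The step needs substitution to win over E2 elimination and cyclisation to win over a second intermolecular amination; unactivated secondary mesylates, a weakly basic but strongly nucleophilic amine and the kinetic advantage of five-membered ring closure should secure both. A cis-pyrrolidine could arise only through ionisation, which these carbons do not undergo. The silyl ethers and the C2 axis are untouched, so the two arms stay equivalent.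

Step 8
Reactants: 11 (2S,5S)-1-benzyl-2,5-bis{[(tert-butyldiphenylsilyl)oxy]methyl}pyrrolidine
Product: 12 [(2S,5S)-1-benzylpyrrolidine-2,5-diyl]dimethanol
Conditions: TBAF, THF, rt
Reagents that add atoms: none
Why: Fluoride desilylation; the N-benzyl group stays and will serve as the chelating tertiary amine.

Step 9
Reactants: 12 [(2S,5S)-1-benzylpyrrolidine-2,5-diyl]dimethanol
Product: 13 [(2S,5S)-1-benzyl-5-{[(tert-butyldimethylsilyl)oxy]methyl}pyrrolidin-2-yl]methanol
Conditions: NaH (1.0 equiv), THF, 0 °C to rt; TBSCl (1.0 equiv)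
Reagents that add atoms: tert-butyl(chloro)dimethylsilane, CC(C)(C)[Si](C)(C)Cl
Why: Monosilylation of a symmetrical diol through its monosodium alkoxide; the two arms are homotopic, so only mono- against bis-silylation matters, and bis-ether and diol can be recycled through step 8.

Step 10
Reactants: 13 [(2S,5S)-1-benzyl-5-{[(tert-butyldimethylsilyl)oxy]methyl}pyrrolidin-2-yl]methanol; 14 2-(3-bromopropyl)-1,3-dioxolane
Product: 17 1-[(2S,5S)-1-benzyl-5-{[(tert-butyldimethylsilyl)oxy]methyl}pyrrolidin-2-yl]-4-(1,3-dioxolan-2-yl)butan-1-ol (both carbinol epimers), via aldehyde 15 (not isolated), via Grignard reagent 16 (not isolated)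
Conditions: (COCl)2, DMSO, CH2Cl2, −78 °C; Et3N; then 16 (from 14, Mg, THF; excess), −78 to 0 °C; H2O
Reagents that add atoms: none
Why: Swern oxidation followed by Grignard addition in the same flask, so that the epimerisable α-amino aldehyde is consumed as it forms; the carbinol configuration is irrelevant because step 11 removes it.

Step 11
Reactants: 17 1-[(2S,5S)-1-benzyl-5-{[(tert-butyldimethylsilyl)oxy]methyl}pyrrolidin-2-yl]-4-(1,3-dioxolan-2-yl)butan-1-ol
Product: 18 1-[(2S,5S)-1-benzyl-5-{[(tert-butyldimethylsilyl)oxy]methyl}pyrrolidin-2-yl]-4-(1,3-dioxolan-2-yl)butan-1-one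
Conditions: Dess–Martin periodinane, CH2Cl2, 0 °C to rt
Reagents that add atoms: none
Why: Dess–Martin oxidation of a secondary alcohol under non-basic conditions, chosen to keep the α-amino ketone from epimerising at the ring carbon.

Step 12
Reactants: 19 (S)-3-bromo-2-methylpropan-1-ol
Product: 20 (S)-(3-bromo-2-methylpropoxy)(tert-butyl)diphenylsilane
Conditions: TBDPSCl, imidazole, CH2Cl2, rt
Reagents that add atoms: tert-butyl(chloro)diphenylsilane, CC(C)(C)[Si](Cl)(c1ccccc1)c1ccccc1
Why: Silylation of a primary alcohol; the chiral-pool stereocentre that becomes the spiro-lactone methyl carbon is not touched.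

Step 13
Reactants: 18 1-[(2S,5S)-1-benzyl-5-{[(tert-butyldimethylsilyl)oxy]methyl}pyrrolidin-2-yl]-4-(1,3-dioxolan-2-yl)butan-1-one; 20 (S)-(3-bromo-2-methylpropoxy)(tert-butyl)diphenylsilane
Product: 22 (2R,4S)-4-[(2S,5S)-1-benzyl-5-{[(tert-butyldimethylsilyl)oxy]methyl}pyrrolidin-2-yl]-1-[(tert-butyldiphenylsilyl)oxy]-7-(1,3-dioxolan-2-yl)-2-methylheptan-4-ol, via Grignard reagent 21 (not isolated)
Conditions: 20, Mg, THF, 40 °C (gives 21); 18, MgBr2·OEt2, CH2Cl2/Et2O, −78 °C; add 21, −78 to −30 °C; H2O
Reagents that add atoms: none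
Why: Chelation-controlled Grignard addition (Cram cyclic model): magnesium bridges the ring nitrogen and the ketone oxygen, and the nucleophile enters from the face of the C–H bond of the adjacent ring carbon, which should give the (S) tertiary carbinol (the future C9); the methyl stereocentre comes unchanged from 20.

Step 14
Reactants: 22 (2R,4S)-4-[(2S,5S)-1-benzyl-5-{[(tert-butyldimethylsilyl)oxy]methyl}pyrrolidin-2-yl]-1-[(tert-butyldiphenylsilyl)oxy]-7-(1,3-dioxolan-2-yl)-2-methylheptan-4-ol
Product: 23 (2R,4S)-4-[(2S,5S)-1-benzyl-5-(hydroxymethyl)pyrrolidin-2-yl]-1-[(tert-butyldiphenylsilyl)oxy]-7-(1,3-dioxolan-2-yl)-2-methylheptan-4-ol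
Conditions: HF·pyridine, pyridine, THF, 0 °C
Reagents that add atoms: none
Why: Selective desilylation: buffered HF·pyridine should cleave the primary tert-butyldimethylsilyl ether and leave the tert-butyldiphenylsilyl ether and the dioxolane.

Step 15
Reactants: 23 (2R,4S)-4-[(2S,5S)-1-benzyl-5-(hydroxymethyl)pyrrolidin-2-yl]-1-[(tert-butyldiphenylsilyl)oxy]-7-(1,3-dioxolan-2-yl)-2-methylheptan-4-ol
Product: 24 (2S,5S)-1-benzyl-5-[(2R,4S)-1-[(tert-butyldiphenylsilyl)oxy]-7-(1,3-dioxolan-2-yl)-4-hydroxy-2-methylheptan-4-yl]pyrrolidine-2-carbaldehyde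
Conditions: (COCl)2, DMSO, Et3N, CH2Cl2, −78 °C; used crude at once
Reagents that add atoms: none
Why: Swern oxidation of the primary alcohol; the tertiary alcohol cannot be oxidised, and the cold work-up limits epimerisation of the α-amino aldehyde.

Step 16
Reactants: 25 (R)-3-bromo-2-methylpropan-1-ol
Product: 26 (R)-(3-bromo-2-methylpropoxy)(tert-butyl)diphenylsilane
Conditions: TBDPSCl, imidazole, CH2Cl2, rt
Reagents that add atoms: tert-butyl(chloro)diphenylsilane, CC(C)(C)[Si](Cl)(c1ccccc1)c1ccccc1
Why: Silylation of a primary alcohol; this enantiomer supplies the methyl carbon of the side lactone.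

Step 17
Reactants: 24 (2S,5S)-1-benzyl-5-[(2R,4S)-1-[(tert-butyldiphenylsilyl)oxy]-7-(1,3-dioxolan-2-yl)-4-hydroxy-2-methylheptan-4-yl]pyrrolidine-2-carbaldehyde; 26 (R)-(3-bromo-2-methylpropoxy)(tert-butyl)diphenylsilane
Product: 28 (1S,3S)-1-{(2S,5S)-1-benzyl-5-[(2R,4S)-1-[(tert-butyldiphenylsilyl)oxy]-7-(1,3-dioxolan-2-yl)-4-hydroxy-2-methylheptan-4-yl]pyrrolidin-2-yl}-4-[(tert-butyldiphenylsilyl)oxy]-3-methylbutan-1-ol, via Grignard reagent 27 (not isolated)
Conditions: 26, Mg, THF (gives 27, 3.5 equiv); 24, MgBr2·OEt2, CH2Cl2/Et2O, −78 °C; H2O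
Reagents that add atoms: none
Why: Chelation-controlled Grignard addition to an α-amino aldehyde: the N–Mg–O five-membered chelate directs attack to the face of the ring C–H bond and should give the syn amino alcohol, the (S) carbinol of the side lactone; the first equivalent of reagent is spent on the tertiary hydroxyl.

Step 18
Reactants: 28 (1S,3S)-1-{(2S,5S)-1-benzyl-5-[(2R,4S)-1-[(tert-butyldiphenylsilyl)oxy]-7-(1,3-dioxolan-2-yl)-4-hydroxy-2-methylheptan-4-yl]pyrrolidin-2-yl}-4-[(tert-butyldiphenylsilyl)oxy]-3-methylbutan-1-ol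
Product: 29 (2R,4S)-4-{(2S,5S)-1-benzyl-5-[(1S,3S)-1,4-dihydroxy-3-methylbutyl]pyrrolidin-2-yl}-7-(1,3-dioxolan-2-yl)-2-methylheptane-1,4-diol
Conditions: TBAF, THF, rt
Reagents that add atoms: none
Why: Fluoride desilylation of both silyl ethers in one operation, treating the two arms together.

Step 19
Reactants: 29 (2R,4S)-4-{(2S,5S)-1-benzyl-5-[(1S,3S)-1,4-dihydroxy-3-methylbutyl]pyrrolidin-2-yl}-7-(1,3-dioxolan-2-yl)-2-methylheptane-1,4-diol
Product: 30 (3R,5S)-5-{(2S,5S)-1-benzyl-5-[(2S,4S)-4-methyl-5-oxooxolan-2-yl]pyrrolidin-2-yl}-5-[3-(1,3-dioxolan-2-yl)propyl]-3-methyloxolan-2-one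
Conditions: TEMPO (0.3 equiv), PhI(OAc)2 (4.5 equiv), AcOH (1 equiv), CH2Cl2, rt
Reagents that add atoms: none
Why: Oxidative lactonisation of two 1,4-diols with the oxoammonium/PhI(OAc)2 system: each primary alcohol is oxidised to the aldehyde, which closes to the lactol with the tertiary or secondary hydroxyl and is oxidised on to the γ-lactone; the amine is kept as its acetate salt, and the methyl-bearing carbons do not epimerise because the aldehydes are trapped as lactols.

Step 20
Reactants: 30 (3R,5S)-5-{(2S,5S)-1-benzyl-5-[(2S,4S)-4-methyl-5-oxooxolan-2-yl]pyrrolidin-2-yl}-5-[3-(1,3-dioxolan-2-yl)propyl]-3-methyloxolan-2-one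
Product: 31 (3R,5S)-5-[3-(1,3-dioxolan-2-yl)propyl]-3-methyl-5-{(2S,5S)-5-[(2S,4S)-4-methyl-5-oxooxolan-2-yl]pyrrolidin-2-yl}oxolan-2-one (handled as its trifluoroacetate salt)
Conditions: H2 (1 atm), Pd(OH)2/C, CF3CO2H (1.1 equiv), dry EtOAc, rt
Reagents that add atoms: none
Why: Hydrogenolysis of the N-benzyl group; the acid keeps the secondary amine protonated so that it cannot attack either γ-lactone, and the dry medium keeps the dioxolane closed so that no aldehyde is present for reductive amination.

Step 21
Reactants: 31 (3R,5S)-5-[3-(1,3-dioxolan-2-yl)propyl]-3-methyl-5-{(2S,5S)-5-[(2S,4S)-4-methyl-5-oxooxolan-2-yl]pyrrolidin-2-yl}oxolan-2-one; 32 pyruvic acid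
Product: 35 target CNP0155196.1, via amino aldehyde 33 (not isolated), via bicyclic enamine 34 (not isolated)
Conditions: pyruvic acid (3 equiv), 1,4-dioxane/H2O (9:1), 80 °C (31 used as its trifluoroacetate salt); NaHCO3 work-up
Reagents that add atoms: none
Why: Proposed new method: the acid medium hydrolyses the dioxolane, the ammonium aldehyde 33 condenses within the seven-membered ring to the iminium ion and its enamine 34, the enamine carbon C6 adds to the ketone carbonyl of pyruvic acid, the tertiary hydroxyl is lost by vinylogous elimination through the enamine, and the carboxylate adds to the conjugated iminium carbon C5 to close the N,O-acetal lactone; the closest known reaction type is the butenolide annulation of an aldehyde with glyoxylic acid and a secondary amine salt, which gives 5-amino- and 5-hydroxybutenolides by the same enamine/oxo acid sequence, and what is new is the α-keto acid and the tethered amine. C5 is expected to settle under thermodynamic control through reversible opening of the aminal, and the amine is never free, which holds back acyl transfer from the lactones.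

## Compound list

1 | 1,2:5,6-di-O-isopropylidene-D-mannitol | CC1(C)OC[C@@H](O1)[C@@H](O)[C@H](O)[C@H]1COC(C)(C)O1 | starting material
2 | (4S,4'S)-4,4'-[(E)-ethene-1,2-diyl]bis(2,2-dimethyl-1,3-dioxolane) | CC1(C)OC[C@@H](O1)/C=C/[C@H]1COC(C)(C)O1 | intermediate
3 | (4S,4'S)-4,4'-(ethane-1,2-diyl)bis(2,2-dimethyl-1,3-dioxolane) | CC1(C)OC[C@@H](O1)CC[C@H]1COC(C)(C)O1 | intermediate
4 | (2S,5S)-hexane-1,2,5,6-tetraol | OC[C@@H](O)CC[C@H](O)CO | intermediate
5 | (2S,5S)-1,6-bis[(tert-butyldiphenylsilyl)oxy]hexane-2,5-diol | CC(C)(C)[Si](c1ccccc1)(c1ccccc1)OC[C@@H](O)CC[C@H](O)CO[Si](c1ccccc1)(c1ccccc1)C(C)(C)C | intermediate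
6 | (2S,5S)-1,6-bis[(tert-butyldiphenylsilyl)oxy]hexane-2,5-diyl dimethanesulfonate | CC(C)(C)[Si](c1ccccc1)(c1ccccc1)OC[C@@H](OS(C)(=O)=O)CC[C@H](OS(C)(=O)=O)CO[Si](c1ccccc1)(c1ccccc1)C(C)(C)C | intermediate
7 | (2R,5R)-1,6-bis[(tert-butyldiphenylsilyl)oxy]hexane-2,5-diyl diacetate | CC(C)(C)[Si](c1ccccc1)(c1ccccc1)OC[C@H](OC(C)=O)CC[C@@H](OC(C)=O)CO[Si](c1ccccc1)(c1ccccc1)C(C)(C)C | intermediate
8 | (2R,5R)-1,6-bis[(tert-butyldiphenylsilyl)oxy]hexane-2,5-diol | CC(C)(C)[Si](c1ccccc1)(c1ccccc1)OC[C@H](O)CC[C@@H](O)CO[Si](c1ccccc1)(c1ccccc1)C(C)(C)C | intermediate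
9 | (2R,5R)-1,6-bis[(tert-butyldiphenylsilyl)oxy]hexane-2,5-diyl dimethanesulfonate | CC(C)(C)[Si](c1ccccc1)(c1ccccc1)OC[C@H](OS(C)(=O)=O)CC[C@@H](OS(C)(=O)=O)CO[Si](c1ccccc1)(c1ccccc1)C(C)(C)C | intermediate
10 | benzylamine | NCc1ccccc1 | starting material
11 | (2S,5S)-1-benzyl-2,5-bis{[(tert-butyldiphenylsilyl)oxy]methyl}pyrrolidine | CC(C)(C)[Si](c1ccccc1)(c1ccccc1)OC[C@@H]1CC[C@@H](CO[Si](c2ccccc2)(c2ccccc2)C(C)(C)C)N1Cc1ccccc1 | intermediate
12 | [(2S,5S)-1-benzylpyrrolidine-2,5-diyl]dimethanol | OC[C@@H]1CC[C@@H](CO)N1Cc1ccccc1 | intermediate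
13 | [(2S,5S)-1-benzyl-5-{[(tert-butyldimethylsilyl)oxy]methyl}pyrrolidin-2-yl]methanol | OC[C@@H]1CC[C@@H](CO[Si](C)(C)C(C)(C)C)N1Cc1ccccc1 | intermediate
14 | 2-(3-bromopropyl)-1,3-dioxolane | BrCCCC1OCCO1 | starting material
15 | (2S,5S)-1-benzyl-5-{[(tert-butyldimethylsilyl)oxy]methyl}pyrrolidine-2-carbaldehyde | O=C[C@@H]1CC[C@@H](CO[Si](C)(C)C(C)(C)C)N1Cc1ccccc1 | intermediate
16 | [3-(1,3-dioxolan-2-yl)propyl]magnesium bromide | Br[Mg]CCCC1OCCO1 | intermediate
17 | 1-[(2S,5S)-1-benzyl-5-{[(tert-butyldimethylsilyl)oxy]methyl}pyrrolidin-2-yl]-4-(1,3-dioxolan-2-yl)butan-1-ol (both carbinol epimers) | OC(CCCC1OCCO1)[C@@H]1CC[C@@H](CO[Si](C)(C)C(C)(C)C)N1Cc1ccccc1 | intermediate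
18 | 1-[(2S,5S)-1-benzyl-5-{[(tert-butyldimethylsilyl)oxy]methyl}pyrrolidin-2-yl]-4-(1,3-dioxolan-2-yl)butan-1-one | O=C(CCCC1OCCO1)[C@@H]1CC[C@@H](CO[Si](C)(C)C(C)(C)C)N1Cc1ccccc1 | intermediate
19 | (S)-3-bromo-2-methylpropan-1-ol | BrC[C@@H](C)CO | starting material
20 | (S)-(3-bromo-2-methylpropoxy)(tert-butyl)diphenylsilane | BrC[C@@H](C)CO[Si](c1ccccc1)(c1ccccc1)C(C)(C)C | intermediate
21 | {(2S)-3-[(tert-butyldiphenylsilyl)oxy]-2-methylpropyl}magnesium bromide | Br[Mg]C[C@@H](C)CO[Si](c1ccccc1)(c1ccccc1)C(C)(C)C | intermediate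
22 | (2R,4S)-4-[(2S,5S)-1-benzyl-5-{[(tert-butyldimethylsilyl)oxy]methyl}pyrrolidin-2-yl]-1-[(tert-butyldiphenylsilyl)oxy]-7-(1,3-dioxolan-2-yl)-2-methylheptan-4-ol | C1COC(O1)CCC[C@](O)(C[C@@H](C)CO[Si](c1ccccc1)(c1ccccc1)C(C)(C)C)[C@@H]1CC[C@@H](CO[Si](C)(C)C(C)(C)C)N1Cc1ccccc1 | intermediate
23 | (2R,4S)-4-[(2S,5S)-1-benzyl-5-(hydroxymethyl)pyrrolidin-2-yl]-1-[(tert-butyldiphenylsilyl)oxy]-7-(1,3-dioxolan-2-yl)-2-methylheptan-4-ol | C1COC(O1)CCC[C@](O)(C[C@@H](C)CO[Si](c1ccccc1)(c1ccccc1)C(C)(C)C)[C@@H]1CC[C@@H](CO)N1Cc1ccccc1 | intermediate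
24 | (2S,5S)-1-benzyl-5-[(2R,4S)-1-[(tert-butyldiphenylsilyl)oxy]-7-(1,3-dioxolan-2-yl)-4-hydroxy-2-methylheptan-4-yl]pyrrolidine-2-carbaldehyde | C1COC(O1)CCC[C@](O)(C[C@@H](C)CO[Si](c1ccccc1)(c1ccccc1)C(C)(C)C)[C@@H]1CC[C@@H](C=O)N1Cc1ccccc1 | intermediate
25 | (R)-3-bromo-2-methylpropan-1-ol | BrC[C@H](C)CO | starting material
26 | (R)-(3-bromo-2-methylpropoxy)(tert-butyl)diphenylsilane | BrC[C@H](C)CO[Si](c1ccccc1)(c1ccccc1)C(C)(C)C | intermediate
27 | {(2R)-3-[(tert-butyldiphenylsilyl)oxy]-2-methylpropyl}magnesium bromide | Br[Mg]C[C@H](C)CO[Si](c1ccccc1)(c1ccccc1)C(C)(C)C | intermediate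
28 | (1S,3S)-1-{(2S,5S)-1-benzyl-5-[(2R,4S)-1-[(tert-butyldiphenylsilyl)oxy]-7-(1,3-dioxolan-2-yl)-4-hydroxy-2-methylheptan-4-yl]pyrrolidin-2-yl}-4-[(tert-butyldiphenylsilyl)oxy]-3-methylbutan-1-ol | C1COC(O1)CCC[C@](O)(C[C@@H](C)CO[Si](c1ccccc1)(c1ccccc1)C(C)(C)C)[C@@H]1CC[C@@H]([C@@H](O)C[C@H](C)CO[Si](c2ccccc2)(c2ccccc2)C(C)(C)C)N1Cc1ccccc1 | intermediate
29 | (2R,4S)-4-{(2S,5S)-1-benzyl-5-[(1S,3S)-1,4-dihydroxy-3-methylbutyl]pyrrolidin-2-yl}-7-(1,3-dioxolan-2-yl)-2-methylheptane-1,4-diol | C1COC(O1)CCC[C@](O)(C[C@@H](C)CO)[C@@H]1CC[C@@H]([C@@H](O)C[C@H](C)CO)N1Cc1ccccc1 | intermediate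
30 | (3R,5S)-5-{(2S,5S)-1-benzyl-5-[(2S,4S)-4-methyl-5-oxooxolan-2-yl]pyrrolidin-2-yl}-5-[3-(1,3-dioxolan-2-yl)propyl]-3-methyloxolan-2-one | C1COC(O1)CCC[C@]2(C[C@@H](C)C(=O)O2)[C@@H]2CC[C@@H]([C@@H]3C[C@H](C)C(=O)O3)N2Cc1ccccc1 | intermediate
31 | (3R,5S)-5-[3-(1,3-dioxolan-2-yl)propyl]-3-methyl-5-{(2S,5S)-5-[(2S,4S)-4-methyl-5-oxooxolan-2-yl]pyrrolidin-2-yl}oxolan-2-one | C1COC(O1)CCC[C@]2(C[C@@H](C)C(=O)O2)[C@@H]2CC[C@@H]([C@@H]3C[C@H](C)C(=O)O3)N2 | intermediate
32 | pyruvic acid | CC(=O)C(=O)O | starting material
33 | 4-[(2S,4R)-4-methyl-2-{(2S,5S)-5-[(2S,4S)-4-methyl-5-oxooxolan-2-yl]pyrrolidin-2-yl}-5-oxooxolan-2-yl]butanal | O=CCCC[C@]1(C[C@@H](C)C(=O)O1)[C@@H]1CC[C@@H]([C@@H]2C[C@H](C)C(=O)O2)N1 | intermediate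
34 | bicyclic enamine: 2,3,7,8,9,9a-hexahydro-1H-pyrrolo[1,2-a]azepine with a C5=C6 double bond, C9 (S) spiro to a (3R)-3-methyloxolan-2-one through its ring oxygen, C9a (S), and C3 (S) bearing (2S,4S)-4-methyl-5-oxooxolan-2-yl | C1=CCC[C@]2(C[C@@H](C)C(=O)O2)[C@@H]2CC[C@@H]([C@@H]3C[C@H](C)C(=O)O3)N12 | intermediate
35 | CNP0155196.1: pyrrolo[1,2-a]azepine (N4, C5–C9, C9a, C1–C3) with a 3-methylfuran-2(5H)-one fused through its C4 (= C6) and C5 (= C5, N,O-acetal, S); C9 (S) spiro to a (3R)-3-methyloxolan-2-one with the ring oxygen on C9; C9a (S); C3 (S) bearing (2S,4S)-4-methyl-5-oxooxolan-2-yl | CC1=C2CC[C@]3(C[C@@H](C)C(=O)O3)[C@@H]3CC[C@@H]([C@@H]4C[C@H](C)C(=O)O4)N3[C@H]2OC1=O | target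

## Step count and least certain steps

Total step count: 21. Longest linear sequence: 19 steps (from 1 through steps 1–11, 13–15 and 17–21); steps 12 and 16 are one-step side branches.

**Step 21 (Proposed new method).** The most likely failure is that pyruvic acid reacts through its enol at the iminium carbon (Mannich direction) instead of being attacked at its ketone carbonyl by the enamine, because an α-keto acid, unlike glyoxylic acid, can enolise. A second risk is acyl transfer from a γ-lactone to the nitrogen whenever the amine is free, and a third is that the aminal equilibrates to the C5 epimer.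

Fallback with known reactions, from 31 to 35: 31 is converted with Boc2O and NaHCO3 into the N-Boc acetal F1, and wet acetone with pyridinium p-toluenesulfonate frees the N-Boc aldehyde F2. TBSOTf and Et3N at −78 °C give the silyl enol ether F3, so that the aldehyde carbon chain is fixed as the nucleophile. A Mukaiyama aldol addition to methyl pyruvate with BF3·OEt2 gives the tertiary aldol F4. CF3CO2H then removes the Boc group; the ammonium aldehyde condenses, loses water through its enamine and lactonises with loss of methanol to 35.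

**Step 7 (key step).** E2 elimination from a secondary mesylate can compete, or the chain can stop after the first displacement and take up a second benzylamine intermolecularly, if the bulky silyloxymethyl groups slow the 5-exo-tet closure.

Fallback, from 8 to 11: diol 8 is converted with SOCl2 and Et3N into the cyclic sulfite F5 and oxidised (RuCl3 cat., NaIO4) to the cyclic sulfate F6. Benzylamine opens F6 once with inversion to the amino sulfate F7, which can no longer be attacked by a second amine because the remaining sulfate monoester is anionic. Heating with base then closes the ring with the second inversion to 11.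

**Step 13.** The Grignard reagent may enolise the ketone (with epimerisation at the ring carbon) or reduce it by β-hydride transfer. Alternatively, the chelate may not form because the nitrogen is flanked by two substituents, so that Felkin-type attack erodes or reverses the face selectivity.

Fallback, from 13 to 22, exchanging the order in which the two carbon groups are introduced: Swern oxidation of 13 and addition of 21 give the secondary alcohol F8, and Dess–Martin oxidation gives the ketone F9. Addition of 16 to F9 under the conditions of step 13 then delivers 22 if the intrinsic bias of these ketones is the non-chelate one.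

**Step 17.** The α-amino aldehyde can epimerise before it reacts, and the neighbouring magnesium alkoxide of the tertiary carbinol can compete for the metal, so that chelate control is lost and the anti amino alcohol forms.

Fallback, from 24 to 28: the addition is run without regard to selectivity, and the mixture of 28 and its carbinol epimer F10 is oxidised with Dess–Martin periodinane to the ketone F11. F11 is reduced with KBH(s-Bu)3 in THF at −78 °C; non-chelate (Felkin–Anh) delivery of hydride to an α-(dialkylamino) ketone gives the syn amino alcohol 28.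

**Step 19.** The oxoammonium oxidant may attack the benzylic tertiary amine, or the secondary carbinol may be oxidised before the lactol has formed.

Fallback, from 29 to 31: hydrogenolysis of 29 over Pd(OH)2/C in the presence of Boc2O gives the N-Boc tetraol F12, in which nitrogen is no longer oxidisable. The same TEMPO/PhI(OAc)2 oxidation gives the N-Boc acetal F1, and anhydrous CF3CO2H returns 31 as its trifluoroacetate salt.

## Further compounds

F1 | step 21 | N-Boc acetal: tert-butyl (2S,5S)-2-{(2S,4R)-2-[3-(1,3-dioxolan-2-yl)propyl]-4-methyl-5-oxooxolan-2-yl}-5-[(2S,4S)-4-methyl-5-oxooxolan-2-yl]pyrrolidine-1-carboxylate | C1COC(O1)CCC[C@]2(C[C@@H](C)C(=O)O2)[C@@H]2CC[C@@H]([C@@H]3C[C@H](C)C(=O)O3)N2C(=O)OC(C)(C)C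
F2 | step 21 | N-Boc aldehyde: tert-butyl (2S,5S)-2-[(2S,4R)-4-methyl-5-oxo-2-(4-oxobutyl)oxolan-2-yl]-5-[(2S,4S)-4-methyl-5-oxooxolan-2-yl]pyrrolidine-1-carboxylate | O=CCCC[C@]1(C[C@@H](C)C(=O)O1)[C@@H]1CC[C@@H]([C@@H]2C[C@H](C)C(=O)O2)N1C(=O)OC(C)(C)C
F3 | step 21 | silyl enol ether of F2 (tert-butyldimethylsilyl, E/Z mixture) | CC(C)(C)[Si](C)(C)OC=CCC[C@]1(C[C@@H](C)C(=O)O1)[C@@H]1CC[C@@H]([C@@H]2C[C@H](C)C(=O)O2)N1C(=O)OC(C)(C)C
F4 | step 21 | tertiary aldol: methyl 3-formyl-2-hydroxy-2-methylpentanoate carrying at C5 the N-Boc pyrrolidinyl bis-lactone of F2 (diastereomers at the two new carbons) | COC(=O)C(C)(O)C(C=O)CC[C@]1(C[C@@H](C)C(=O)O1)[C@@H]1CC[C@@H]([C@@H]2C[C@H](C)C(=O)O2)N1C(=O)OC(C)(C)C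
F5 | step 7 | (4R,7R)-4,7-bis{[(tert-butyldiphenylsilyl)oxy]methyl}-1,3,2-dioxathiepane 2-oxide | O=S1O[C@@H](CO[Si](c2ccccc2)(c2ccccc2)C(C)(C)C)CC[C@H](CO[Si](c2ccccc2)(c2ccccc2)C(C)(C)C)O1
F6 | step 7 | (4R,7R)-4,7-bis{[(tert-butyldiphenylsilyl)oxy]methyl}-1,3,2-dioxathiepane 2,2-dioxide | O=S1(=O)O[C@@H](CO[Si](c2ccccc2)(c2ccccc2)C(C)(C)C)CC[C@H](CO[Si](c2ccccc2)(c2ccccc2)C(C)(C)C)O1
F7 | step 7 | (2R,5S)-5-(benzylamino)-1,6-bis[(tert-butyldiphenylsilyl)oxy]hexan-2-yl hydrogen sulfate | OS(=O)(=O)O[C@@H](CO[Si](c1ccccc1)(c1ccccc1)C(C)(C)C)CC[C@@H](CO[Si](c1ccccc1)(c1ccccc1)C(C)(C)C)NCc1ccccc1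
F8 | step 13 | (3R)-1-[(2S,5S)-1-benzyl-5-{[(tert-butyldimethylsilyl)oxy]methyl}pyrrolidin-2-yl]-4-[(tert-butyldiphenylsilyl)oxy]-3-methylbutan-1-ol (both carbinol epimers) | OC(C[C@@H](C)CO[Si](c1ccccc1)(c1ccccc1)C(C)(C)C)[C@@H]1CC[C@@H](CO[Si](C)(C)C(C)(C)C)N1Cc1ccccc1
F9 | step 13 | (3R)-1-[(2S,5S)-1-benzyl-5-{[(tert-butyldimethylsilyl)oxy]methyl}pyrrolidin-2-yl]-4-[(tert-butyldiphenylsilyl)oxy]-3-methylbutan-1-one | O=C(C[C@@H](C)CO[Si](c1ccccc1)(c1ccccc1)C(C)(C)C)[C@@H]1CC[C@@H](CO[Si](C)(C)C(C)(C)C)N1Cc1ccccc1
F10 | step 17 | (1R)-carbinol epimer of 28 | C1COC(O1)CCC[C@](O)(C[C@@H](C)CO[Si](c1ccccc1)(c1ccccc1)C(C)(C)C)[C@@H]1CC[C@@H]([C@H](O)C[C@H](C)CO[Si](c2ccccc2)(c2ccccc2)C(C)(C)C)N1Cc1ccccc1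
F11 | step 17 | ketone from 28: (3S)-1-{(2S,5S)-1-benzyl-5-[(2R,4S)-1-[(tert-butyldiphenylsilyl)oxy]-7-(1,3-dioxolan-2-yl)-4-hydroxy-2-methylheptan-4-yl]pyrrolidin-2-yl}-4-[(tert-butyldiphenylsilyl)oxy]-3-methylbutan-1-one | C1COC(O1)CCC[C@](O)(C[C@@H](C)CO[Si](c1ccccc1)(c1ccccc1)C(C)(C)C)[C@@H]1CC[C@@H](C(=O)C[C@H](C)CO[Si](c2ccccc2)(c2ccccc2)C(C)(C)C)N1Cc1ccccc1
F12 | step 19 | N-Boc tetraol: tert-butyl (2S,5S)-2-[(1S,3S)-1,4-dihydroxy-3-methylbutyl]-5-[(2R,4S)-7-(1,3-dioxolan-2-yl)-1,4-dihydroxy-2-methylheptan-4-yl]pyrrolidine-1-carboxylate | C1COC(O1)CCC[C@](O)(C[C@@H](C)CO)[C@@H]1CC[C@@H]([C@@H](O)C[C@H](C)CO)N1C(=O)OC(C)(C)C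
A1 | alternative 1 | saturated tetracyclic amine bis-lactone (35 without the butenolide, C5 and C6 as CH2) | C1CCC[C@]2(C[C@@H](C)C(=O)O2)[C@@H]2CC[C@@H]([C@@H]3C[C@H](C)C(=O)O3)N12
A2 | alternative 1 | bis(homoallylic alcohol): (9S,9aS)-9-allyl-octahydropyrrolo[1,2-a]azepin-9-ol bearing at C3 (S) an (S)-1-hydroxybut-3-enyl group | C1CCC[C@](O)(CC=C)[C@@H]2CC[C@@H]([C@@H](O)CC=C)N12
A3 | alternative 2 | tricyclic C9 ketone: aminal butenolide-fused pyrrolo[1,2-a]azepin-9-one with the side lactone at C3 | CC1=C2CCC(=O)[C@@H]3CC[C@@H]([C@@H]4C[C@H](C)C(=O)O4)N3[C@H]2OC1=O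
A4 | alternative 2 | cyclopropanol with N-bound butenolide: 1-{(2S,5S)-1-[(2S)-4-methyl-5-oxo-2,5-dihydrofuran-2-yl]-5-[(2S,4S)-4-methyl-5-oxooxolan-2-yl]pyrrolidin-2-yl}cyclopropan-1-ol | OC1(CC1)[C@@H]1CC[C@@H]([C@@H]2C[C@H](C)C(=O)O2)N1[C@@H]1C=C(C)C(=O)O1
A5 | alternative 3 | N-benzyl trans-pyrrolidine bis-lactone with the diethyl acetal / tert-butyl ester arm | CCOC(OCC)/C(CC[C@]1(C[C@@H](C)C(=O)O1)[C@@H]1CC[C@@H]([C@@H]2C[C@H](C)C(=O)O2)N1Cc1ccccc1)=C(/C)C(=O)OC(C)(C)C
A6 | alternative 3 | open-chain Z-alkene amino acid: secondary N-benzylamine at the future C3, Z trisubstituted C9=C9a alkene, free carboxylic acid and the acetal/ester arm | CCOC(OCC)/C(=C(/C)C(=O)OC(C)(C)C)CC/C(=C/CC[C@H](NCc1ccccc1)[C@@H]1C[C@H](C)C(=O)O1)C[C@@H](C)C(=O)O
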